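**Retrosynthetic overview**
Ring A is a cyclohexene whose only alkene, C3=C4 (C18 methyl on C4), lies beside the quaternary fusion carbon C5. Breaking C1–C2 and C5–C10 is therefore a retro-Diels–Alder cut that opens both rings to one chain, with C8 and C9 on the link C6–C7–C8–C9.
A phenylsulfonyl group on C1 activates the dienophile C1=C10 and is removed reductively afterwards, so rings A and B form together, in one step, from an acyclic triene.
The triene is cut at C5–C6 (Negishi coupling of a C6 alkylzinc with a geometrically defined enol tosylate), at C2=C3 (Wittig) and at C1=C10 (Horner–Wadsworth–Emmons).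
C8 comes from desymmetrised 3-methylglutaric anhydride and C9 from two successive lactone enolate alkylations; the lactone rings are temporary templates only.
The last C–C bond is C12–C13: a second Negishi coupling joins the decalin iodide to a (Z)-iodoalkene that already carries the docosanoate.

Key step: step 15

Assumption: atom labels C1–C20 follow clerodane numbering, and (DHQ)2AQN is taken to give the (R)-half-ester 2; if the sense proved opposite, the pseudoenantiomeric (DHQD)2AQN would be used in the same way.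

**Step 1**
Reactants: 1 3-methylglutaric anhydride
Product: 2 (R)-5-methoxy-3-methyl-5-oxopentanoic acid
Conditions: MeOH (10 equiv), (DHQ)2AQN (cat.), Et2O, −40 °C
Reagents that add atoms: methanol, CO
Why: Catalytic desymmetrising alcoholysis of a prochiral cyclic anhydride, in which the cinchona amine activates methanol by general-base catalysis and tells the two enantiotopic carbonyl groups apart, which sets C8 as R.

**Step 2**
Reactants: 2 (R)-5-methoxy-3-methyl-5-oxopentanoic acid
Product: 4 (R)-4-methyloxan-2-one, via hydroxy ester 3 (not isolated)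
Conditions: BH3·SMe2, THF, 0 °C → rt; H2O; then TsOH·H2O (cat.), PhMe, rt
Reagents that add atoms: none
Why: Chemoselective borane reduction takes the free acid much faster than the methyl ester, and the 5-hydroxy ester then closes by acid-catalysed lactonisation without touching C8.

**Step 3**
Reactants: 4 (R)-4-methyloxan-2-one
Product: 6 (3S,4R)-3,4-dimethyloxan-2-one, via lithium enolate 5 (not isolated)
Conditions: LiN(i-Pr)2, THF, −78 °C; MeI, −78 → −40 °C
Reagents that add atoms: iodomethane, CI
Why: Kinetic lactone enolate alkylation brings in C20 mainly anti to the ring methyl, and the new centre does not matter because it is planarised again in step 4.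

**Step 4**
Reactants: 6 (3S,4R)-3,4-dimethyloxan-2-one; 7 allyl bromide
Product: 9 (3S,4R)-3-allyl-3,4-dimethyloxan-2-one, via lithium enolate 8 (not isolated)
Conditions: LiN(i-Pr)2, THF/DMPU, −78 °C; then 7, −78 → −20 °C
Reagents that add atoms: none
Why: Alkylation of the tetrasubstituted lactone enolate, in which allylic strain with the C20 methyl turns the C17 methyl pseudoaxial so that allyl bromide should attack the opposite face, setting the quaternary C9 with the allyl group trans to C17.

**Step 5**
Reactants: 9 (3S,4R)-3-allyl-3,4-dimethyloxan-2-one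
Product: 11 (3S)-3-[(2R)-4-hydroxybutan-2-yl]-3-methyloxolan-2-one, via hydroxyethyl δ-lactone 10 (not isolated)
Conditions: O3, CH2Cl2/MeOH, −78 °C; NaBH4, −78 → 0 °C; then camphorsulfonic acid (cat.), CH2Cl2, rt
Reagents that add atoms: ozone, [O-][O+]=O
Why: Ozonolysis with reductive work-up trims the allyl group to a 2-hydroxyethyl arm, and acid-catalysed translactonisation should then move the acyl group onto it because a γ-lactone is more stable than a δ-lactone, C8 and C9 taking no part.

**Step 6**
Reactants: 11 (3S)-3-[(2R)-4-hydroxybutan-2-yl]-3-methyloxolan-2-one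
Product: 12 (3S)-3-[(2R)-4-iodobutan-2-yl]-3-methyloxolan-2-one
Conditions: I2, PPh3, imidazole, CH2Cl2, 0 °C → rt
Reagents that add atoms: iodine, II
Why: Appel-type iodination converts the unhindered primary C6 alcohol by SN2 displacement of its alkoxyphosphonium ion and leaves the lactone alone.

**Step 7**
Reactants: 13 methyl 2-methyl-3-oxobutanoate
Product: 14 methyl (E)-2-methyl-3-(tosyloxy)but-2-enoate
Conditions: TsCl, N-methylimidazole, Et3N, CH2Cl2, 0 °C → rt
Reagents that add atoms: 4-toluenesulfonyl chloride, Cc1ccc(cc1)S(=O)(=O)Cl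
Why: Stereodefined enol sulfonylation of an α-substituted β-keto ester, in which an amine base without a chelating metal favours the dipole-minimised enolate (oxygen trans to the ester) and the N-sulfonylimidazolium salt traps it as the (E)-tosylate.

**Step 8**
Reactants: 12 (3S)-3-[(2R)-4-iodobutan-2-yl]-3-methyloxolan-2-one; 14 methyl (E)-2-methyl-3-(tosyloxy)but-2-enoate
Product: 16 methyl (2E,6R)-2,3-dimethyl-6-[(3S)-3-methyl-2-oxooxolan-3-yl]hept-2-enoate, via alkylzinc iodide 15 (not isolated)
Conditions: Zn dust (I2-activated), DMA, 40 °C; then 14, Pd(PPh3)4 (5 mol %), THF/DMA, 60 °C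
Reagents that add atoms: none
Why: Direct zinc insertion tolerates the lactone, and the Negishi coupling of the alkylzinc iodide with the ester-activated enol tosylate runs through oxidative addition, transmetalation and reductive elimination with retention, so C6 should end up trans to the ester carbon C3.

**Step 9**
Reactants: 16 methyl (2E,6R)-2,3-dimethyl-6-[(3S)-3-methyl-2-oxooxolan-3-yl]hept-2-enoate
Product: 17 (2E,6R,7S)-7-(hydroxymethyl)-2,3,6,7-tetramethylnon-2-ene-1,9-diol
Conditions: LiAlH4, THF, 0 °C → rt; aqueous work-up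
Reagents that add atoms: none
Why: Exhaustive hydride reduction takes the hindered enoate to the allylic alcohol by 1,2-attack and opens the lactone to the C10/C12 diol without touching a stereocentre or the alkene.

**Step 10**
Reactants: 17 (2E,6R,7S)-7-(hydroxymethyl)-2,3,6,7-tetramethylnon-2-ene-1,9-diol
Product: 18 (2E,6R,7S)-9-hydroxy-7-(hydroxymethyl)-2,3,6,7-tetramethylnon-2-enal
Conditions: MnO2 (activated, excess), CH2Cl2, rt
Reagents that add atoms: none
Why: Selective allylic oxidation, since activated MnO2 oxidises the allylic C3 hydroxyl far faster than the two saturated primary alcohols.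

**Step 11**
Reactants: 18 (2E,6R,7S)-9-hydroxy-7-(hydroxymethyl)-2,3,6,7-tetramethylnon-2-enal
Product: 19 (2S,3R,6E)-2-(2-hydroxyethyl)-2,3,6,7-tetramethylnona-6,8-dien-1-ol
Conditions: Ph3PCH3Br, KOt-Bu (excess of both), THF, 0 °C; then 18, −78 → 0 °C
Reagents that add atoms: methyltriphenylphosphonium bromide, C[P+](c1ccccc1)(c1ccccc1)c1ccccc1.[Br-]
Why: Wittig methylenation with a non-stabilised ylide (the surplus is parked on the two hydroxyl groups) adds C2 faster than the enal can be deprotonated, so the C4=C5 geometry should be kept.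

**Step 12**
Reactants: 19 (2S,3R,6E)-2-(2-hydroxyethyl)-2,3,6,7-tetramethylnona-6,8-dien-1-ol
Product: 20 (2S,3R,6E)-2-[2-(tert-butyldimethylsilyloxy)ethyl]-2,3,6,7-tetramethylnona-6,8-dien-1-ol
Conditions: TBSCl (1.05 equiv), imidazole, CH2Cl2, −20 → 0 °C
Reagents that add atoms: tert-butyldimethylsilyl chloride, CC(C)(C)[Si](C)(C)Cl
Why: Sterically controlled monosilylation, because the C12 hydroxyl at the end of the ethyl arm should react much faster than the neopentyl C10 hydroxyl next to quaternary C9.

**Step 13**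
Reactants: 20 (2S,3R,6E)-2-[2-(tert-butyldimethylsilyloxy)ethyl]-2,3,6,7-tetramethylnona-6,8-dien-1-ol
Product: 21 (2S,3R,6E)-2-[2-(tert-butyldimethylsilyloxy)ethyl]-2,3,6,7-tetramethylnona-6,8-dienal
Conditions: Dess–Martin periodinane, CH2Cl2, 0 °C → rt
Reagents that add atoms: none
Why: Dess–Martin oxidation handles hindered neopentyl alcohols under nearly neutral conditions, spares the diene and the silyl ether, and the aldehyde cannot epimerise because C9 bears no hydrogen.

**Step 14**
Reactants: 21 (2S,3R,6E)-2-[2-(tert-butyldimethylsilyloxy)ethyl]-2,3,6,7-tetramethylnona-6,8-dienal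
Product: 22 [(1E,3S,4R,7E)-3-[2-(tert-butyldimethylsilyloxy)ethyl]-3,4,7,8-tetramethyldeca-1,7,9-trien-1-yl]sulfonylbenzene
Conditions: (EtO)2P(O)CH2SO2Ph, NaH, THF, 0 °C; then 21, 0 °C → rt
Reagents that add atoms: diethyl [(phenylsulfonyl)methyl]phosphonate, CCOP(=O)(OCC)CS(=O)(=O)c1ccccc1
Why: Horner–Wadsworth–Emmons olefination with the sulfonyl-stabilised phosphonate anion adds C1 and should give the (E)-vinyl sulfone, while the lack of a hydrogen on C9 rules out drift to an allyl sulfone.

**Step 15**
Reactants: 22 [(1E,3S,4R,7E)-3-[2-(tert-butyldimethylsilyloxy)ethyl]-3,4,7,8-tetramethyldeca-1,7,9-trien-1-yl]sulfonylbenzene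
Product: 23 tert-butyldimethyl{2-[(1S,2R,4aR,8R,8aR)-1,2,4a,5-tetramethyl-8-(phenylsulfonyl)-1,2,3,4,4a,7,8,8a-octahydronaphthalen-1-yl]ethoxy}silane
Conditions: PhMe (0.01 M), BHT (cat.), degassed, sealed tube, 160–180 °C
Reagents that add atoms: none
Why: The diene C2=C3–C4=C5 and the (E)-vinyl sulfone C1=C10 of the same chain should combine in a concerted, suprafacial [4+2] cycloaddition that makes C1–C2 and C5–C10 together; the closest known reaction type is the thermal type 1 intramolecular Diels–Alder reaction of sulfonyl-terminated 1,7,9-decatrienes. Ring A closes as the six-membered cycloadduct ring, with the new alkene appearing at C3=C4, and ring B closes in the fused mode as a six-membered ring through the link C6–C7–C8–C9 folded as a chair. C6 holds the outer position on C5 and both alkene geometries are carried over, so the arrangement with the sulfonyl group endo and C9 exo gives H10 anti to C19 (trans fusion, C5 and C10) and an equatorial sulfonyl group on C1 cis to H10. The sense of C5 and C10 relative to the existing centres is fixed by C8 and C9, since only one diene face is reached with the C17 methyl and the C11 arm both equatorial on that chair, which leaves C20 axial and syn to C19. The step needs trans over cis fusion and one diene face: the cis-forming mode would tuck the fully substituted C9 under the diene against the C18 methyl, and the other face would cost an axial C17 and an axial C11 arm. The electron-poor sulfone and the geminal substitution at C9 should allow a temperature at which ring closure still outruns the 1,5-hydrogen shift from the inner C19 methyl.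

**Step 16**
Reactants: 23 tert-butyldimethyl{2-[(1S,2R,4aR,8R,8aR)-1,2,4a,5-tetramethyl-8-(phenylsulfonyl)-1,2,3,4,4a,7,8,8a-octahydronaphthalen-1-yl]ethoxy}silane
Product: 24 tert-butyldimethyl{2-[(1S,2R,4aR,8aR)-1,2,4a,5-tetramethyl-1,2,3,4,4a,7,8,8a-octahydronaphthalen-1-yl]ethoxy}silane
Conditions: Na(Hg) (6 %), Na2HPO4, MeOH/THF, −20 °C → rt
Reagents that add atoms: none
Why: Reductive desulfonylation by electron transfer, in which the sulfone radical anion splits into benzenesulfinate and a C1 radical that is reduced and protonated, erasing the C1 centre while the alkene and the silyl ether stay.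

**Step 17**
Reactants: 24 tert-butyldimethyl{2-[(1S,2R,4aR,8aR)-1,2,4a,5-tetramethyl-1,2,3,4,4a,7,8,8a-octahydronaphthalen-1-yl]ethoxy}silane
Product: 25 2-[(1S,2R,4aR,8aR)-1,2,4a,5-tetramethyl-1,2,3,4,4a,7,8,8a-octahydronaphthalen-1-yl]ethanol
Conditions: HF·pyridine, pyridine, THF, 0 °C → rt
Reagents that add atoms: none
Why: Fluoride-driven desilylation of a primary TBS ether, pulled by the strong Si–F bond and mild enough for the trisubstituted alkene.

**Step 18**
Reactants: 25 2-[(1S,2R,4aR,8aR)-1,2,4a,5-tetramethyl-1,2,3,4,4a,7,8,8a-octahydronaphthalen-1-yl]ethanol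
Product: 26 (1S,2R,4aR,8aR)-1-(2-iodoethyl)-1,2,4a,5-tetramethyl-1,2,3,4,4a,7,8,8a-octahydronaphthalene
Conditions: I2, PPh3, imidazole, CH2Cl2, 0 °C → rt
Reagents that add atoms: iodine, II
Why: Appel-type iodination of the primary C12 alcohol by SN2 displacement one carbon away from the quaternary centre, under conditions that do not add to the hindered alkene.

**Step 19**
Reactants: 27 2-butyne-1,4-diol
Product: 28 4-(tert-butyldimethylsilyloxy)but-2-yn-1-ol
Conditions: 27 (3 equiv), TBSCl (1 equiv), imidazole, DMF, 0 °C → rt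
Reagents that add atoms: tert-butyldimethylsilyl chloride, CC(C)(C)[Si](C)(C)Cl
Why: Statistical monosilylation of a cheap symmetrical diol used in excess, the water-soluble surplus being washed out.

**Step 20**
Reactants: 28 4-(tert-butyldimethylsilyloxy)but-2-yn-1-ol
Product: 30 (Z)-4-(tert-butyldimethylsilyloxy)-3-iodobut-2-en-1-ol, via cyclic alkenylaluminate 29 (not isolated)
Conditions: NaAlH2(OCH2CH2OCH3)2, THF, 0 °C → rt; then I2, THF, −78 → 0 °C
Reagents that add atoms: iodine, II
Why: Hydroxyl-directed anti hydroalumination of the propargylic alcohol puts aluminium on the distal alkyne carbon within a five-membered alkoxyaluminate ring and hydride trans to it, and iodinolysis of the C–Al bond with retention should give the iodide cis to the CH2OH group.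

**Step 21**
Reactants: 30 (Z)-4-(tert-butyldimethylsilyloxy)-3-iodobut-2-en-1-ol; 31 docosanoyl chloride
Product: 32 (Z)-4-(tert-butyldimethylsilyloxy)-3-iodobut-2-en-1-yl docosanoate
Conditions: Et3N, DMAP (cat.), CH2Cl2, 0 °C → rt
Reagents that add atoms: none
Why: DMAP-catalysed acylation of the only free hydroxyl (C15) through the acylpyridinium ion, with no effect on the alkenyl iodide or its geometry.

**Step 22**
Reactants: 26 (1S,2R,4aR,8aR)-1-(2-iodoethyl)-1,2,4a,5-tetramethyl-1,2,3,4,4a,7,8,8a-octahydronaphthalene; 32 (Z)-4-(tert-butyldimethylsilyloxy)-3-iodobut-2-en-1-yl docosanoate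
Product: 34 (E)-3-[(tert-butyldimethylsilyloxy)methyl]-5-[(1S,2R,4aR,8aR)-1,2,4a,5-tetramethyl-1,2,3,4,4a,7,8,8a-octahydronaphthalen-1-yl]pent-2-en-1-yl docosanoate, via alkylzinc iodide 33 (not isolated)
Conditions: Zn dust (I2-activated), DMA, 40 °C; then 32 (slight excess), Pd(PPh3)4 (5 mol %), THF/DMA, rt
Reagents that add atoms: none
Why: Negishi coupling in which oxidative addition of zerovalent palladium to the alkenyl C–I bond should be much faster than ionisation of the allylic ester, the alkylzinc tolerates the ester, and retention places C12 cis to C15.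

**Step 23**
Reactants: 34 (E)-3-[(tert-butyldimethylsilyloxy)methyl]-5-[(1S,2R,4aR,8aR)-1,2,4a,5-tetramethyl-1,2,3,4,4a,7,8,8a-octahydronaphthalen-1-yl]pent-2-en-1-yl docosanoate
Product: 35 (E)-3-(hydroxymethyl)-5-[(1S,2R,4aR,8aR)-1,2,4a,5-tetramethyl-1,2,3,4,4a,7,8,8a-octahydronaphthalen-1-yl]pent-2-en-1-yl docosanoate (CNP0279526.1)
Conditions: HF·pyridine, pyridine, THF, 0 °C → rt
Reagents that add atoms: none
Why: Buffered fluoride desilylation frees the C16 hydroxyl without cleaving the ester, and acyl migration is geometrically barred because C15 and C16 lie trans across the alkene.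

**Compound list**
1 | 3-methylglutaric anhydride | CC1CC(=O)OC(=O)C1 | starting material
2 | (R)-5-methoxy-3-methyl-5-oxopentanoic acid | COC(=O)C[C@H](C)CC(=O)O | intermediate
3 | methyl (R)-5-hydroxy-3-methylpentanoate | COC(=O)C[C@H](C)CCO | intermediate
4 | (R)-4-methyloxan-2-one | O=C1C[C@H](C)CCO1 | intermediate
5 | lithium enolate of 4 | [Li]OC1=C[C@H](C)CCO1 | intermediate
6 | (3S,4R)-3,4-dimethyloxan-2-one (trans) | O=C1[C@@H](C)[C@H](C)CCO1 | intermediate
7 | allyl bromide | C=CCBr | starting material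
8 | lithium enolate of 6 | [Li]OC1=C(C)[C@H](C)CCO1 | intermediate
9 | (3S,4R)-3-allyl-3,4-dimethyloxan-2-one | O=C1[C@](CC=C)(C)[C@H](C)CCO1 | intermediate
10 | (3S,4R)-3-(2-hydroxyethyl)-3,4-dimethyloxan-2-one | O=C1[C@](CCO)(C)[C@H](C)CCO1 | intermediate
11 | (3S)-3-[(2R)-4-hydroxybutan-2-yl]-3-methyloxolan-2-one | O=C1OCC[C@@]1(C)[C@H](C)CCO | intermediate
12 | (3S)-3-[(2R)-4-iodobutan-2-yl]-3-methyloxolan-2-one | O=C1OCC[C@@]1(C)[C@H](C)CCI | intermediate
13 | methyl 2-methyl-3-oxobutanoate | CC(=O)C(C)C(=O)OC | starting material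
14 | methyl (E)-2-methyl-3-(tosyloxy)but-2-enoate | C/C(OS(=O)(=O)c1ccc(C)cc1)=C(/C)C(=O)OC | intermediate
15 | alkylzinc iodide from 12 (zinc on C6) | O=C1OCC[C@@]1(C)[C@H](C)CC[Zn]I | intermediate
16 | methyl (2E,6R)-2,3-dimethyl-6-[(3S)-3-methyl-2-oxooxolan-3-yl]hept-2-enoate | O=C1OCC[C@@]1(C)[C@H](C)CC/C(C)=C(\C)C(=O)OC | intermediate
17 | (2E,6R,7S)-7-(hydroxymethyl)-2,3,6,7-tetramethylnon-2-ene-1,9-diol | OCC[C@@](CO)(C)[C@H](C)CC/C(C)=C(\C)CO | intermediate
18 | (2E,6R,7S)-9-hydroxy-7-(hydroxymethyl)-2,3,6,7-tetramethylnon-2-enal | OCC[C@@](CO)(C)[C@H](C)CC/C(C)=C(\C)C=O | intermediate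
19 | (2S,3R,6E)-2-(2-hydroxyethyl)-2,3,6,7-tetramethylnona-6,8-dien-1-ol | OCC[C@@](CO)(C)[C@H](C)CC/C(C)=C(\C)C=C | intermediate
20 | (2S,3R,6E)-2-[2-(tert-butyldimethylsilyloxy)ethyl]-2,3,6,7-tetramethylnona-6,8-dien-1-ol | CC(C)(C)[Si](C)(C)OCC[C@@](CO)(C)[C@H](C)CC/C(C)=C(\C)C=C | intermediate
21 | (2S,3R,6E)-2-[2-(tert-butyldimethylsilyloxy)ethyl]-2,3,6,7-tetramethylnona-6,8-dienal | CC(C)(C)[Si](C)(C)OCC[C@@](C=O)(C)[C@H](C)CC/C(C)=C(\C)C=C | intermediate
22 | [(1E,3S,4R,7E)-3-[2-(tert-butyldimethylsilyloxy)ethyl]-3,4,7,8-tetramethyldeca-1,7,9-trien-1-yl]sulfonylbenzene | CC(C)(C)[Si](C)(C)OCC[C@@](/C=C/S(=O)(=O)c1ccccc1)(C)[C@H](C)CC/C(C)=C(\C)C=C | intermediate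
23 | tert-butyldimethyl{2-[(1S,2R,4aR,8R,8aR)-1,2,4a,5-tetramethyl-8-(phenylsulfonyl)-1,2,3,4,4a,7,8,8a-octahydronaphthalen-1-yl]ethoxy}silane | CC(C)(C)[Si](C)(C)OCC[C@@]1(C)[C@H](C)CC[C@@]2(C)C(C)=CC[C@@H](S(=O)(=O)c3ccccc3)[C@H]12 | intermediate
24 | tert-butyldimethyl{2-[(1S,2R,4aR,8aR)-1,2,4a,5-tetramethyl-1,2,3,4,4a,7,8,8a-octahydronaphthalen-1-yl]ethoxy}silane | CC(C)(C)[Si](C)(C)OCC[C@@]1(C)[C@H](C)CC[C@@]2(C)C(C)=CCC[C@H]12 | intermediate
25 | 2-[(1S,2R,4aR,8aR)-1,2,4a,5-tetramethyl-1,2,3,4,4a,7,8,8a-octahydronaphthalen-1-yl]ethanol | OCC[C@@]1(C)[C@H](C)CC[C@@]2(C)C(C)=CCC[C@H]12 | intermediate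
26 | (1S,2R,4aR,8aR)-1-(2-iodoethyl)-1,2,4a,5-tetramethyl-1,2,3,4,4a,7,8,8a-octahydronaphthalene | ICC[C@@]1(C)[C@H](C)CC[C@@]2(C)C(C)=CCC[C@H]12 | intermediate
27 | 2-butyne-1,4-diol | OCC#CCO | starting material
28 | 4-(tert-butyldimethylsilyloxy)but-2-yn-1-ol | OCC#CCO[Si](C)(C)C(C)(C)C | intermediate
29 | sodium salt of the five-membered cyclic alkenyl(alkoxy)aluminate from 28 | [Na+].COCCO[Al-]1(OCCOC)OCC=C1CO[Si](C)(C)C(C)(C)C | intermediate
30 | (Z)-4-(tert-butyldimethylsilyloxy)-3-iodobut-2-en-1-ol | OC/C=C(/CO[Si](C)(C)C(C)(C)C)I | intermediate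
31 | docosanoyl chloride | CCCCCCCCCCCCCCCCCCCCCC(=O)Cl | starting material
32 | (Z)-4-(tert-butyldimethylsilyloxy)-3-iodobut-2-en-1-yl docosanoate | CCCCCCCCCCCCCCCCCCCCCC(=O)OC/C=C(/CO[Si](C)(C)C(C)(C)C)I | intermediate
33 | alkylzinc iodide from 26 (zinc on C12) | I[Zn]CC[C@@]1(C)[C@H](C)CC[C@@]2(C)C(C)=CCC[C@H]12 | intermediate
34 | (E)-3-[(tert-butyldimethylsilyloxy)methyl]-5-[(1S,2R,4aR,8aR)-1,2,4a,5-tetramethyl-1,2,3,4,4a,7,8,8a-octahydronaphthalen-1-yl]pent-2-en-1-yl docosanoate | CCCCCCCCCCCCCCCCCCCCCC(=O)OC/C=C(/CO[Si](C)(C)C(C)(C)C)CC[C@@]1(C)[C@H](C)CC[C@@]2(C)C(C)=CCC[C@H]12 | intermediate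
35 | (E)-3-(hydroxymethyl)-5-[(1S,2R,4aR,8aR)-1,2,4a,5-tetramethyl-1,2,3,4,4a,7,8,8a-octahydronaphthalen-1-yl]pent-2-en-1-yl docosanoate (CNP0279526.1) | CCCCCCCCCCCCCCCCCCCCCC(=O)OC/C=C(/CO)CC[C@@]1(C)[C@H](C)CC[C@@]2(C)C(C)=CCC[C@H]12 | target

**Step count**
Total: 23 steps. Longest linear sequence: 19 steps (steps 1–6, 8–18, 22 and 23).

**Steps most likely to fail**

Step 15. Bond formation at the fully substituted C5, next to quaternary C9, may be slow enough that the 1,5-hydrogen shift from the inner C19 methyl to C2 consumes the diene first. The weak endo preference of a sulfonyl group may also erode the trans/cis selectivity at the temperature required.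
The fallback sets out from 21 and comes back at 24. It swaps the activating group for a formyl group that answers to a Lewis acid, so the cycloaddition can run far below the temperature of the hydrogen shift.
- Horner–Wadsworth–Emmons olefination of 21 with triethyl phosphonoacetate and NaH would give the ethyl (E)-trienoate F1.
- Reduction with i-Bu2AlH would give the allylic alcohol F2, and MnO2 would give the trienal F3.
- Me2AlCl in CH2Cl2 (−78 → 0 °C) should promote the same intramolecular Diels–Alder closure with a strongly endo formyl group, giving the trans-fused C1-carbaldehyde F4.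
- Tsuji–Wilkinson decarbonylation with RhCl(PPh3)3 in hot PhMe would remove the formyl carbon and deliver 24.

Step 8. Oxidative addition of zerovalent palladium into the hindered, tetrasubstituted C–OTs bond may lag behind protodezincation or β-hydride loss from the alkyl partner. A competing addition–elimination pathway could also leak alkene geometry.
The fallback sets out from 12 and comes back at 16. It replaces the zinc nucleophile by a borane made through hydroboration.
- E2 elimination of 12 with KOt-Bu in THF would give the vinyl lactone F5.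
- Hydroboration with 9-borabicyclo[3.3.1]nonane would give the B-alkyl borane F6.
- A B-alkyl Suzuki–Miyaura coupling of F6 with 14 [PdCl2(dppf), Cs2CO3, DMF/THF/H2O, 50 °C] should form the same C5–C6 bond with retention and give 16.

Step 22. Zerovalent palladium may ionise the allylic docosanoate of 32 or of 34. That would cause loss of the ester, allylic substitution by the zinc reagent, or leakage of alkene geometry through a π-allyl complex.
The fallback sets out from 30 (with 26 as before) and comes back at 34. It postpones the acylation until after the coupling.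
- Alcohol 30 would be capped with Et3SiCl and imidazole as the triethylsilyl ether F7.
- The zinc reagent 33 would be coupled with F7 under Pd(PPh3)4 to give the bis-silyl ether F8.
- The more labile triethylsilyl ether would be cleaved selectively (pyridinium tosylate, MeOH, 0 °C) to the C15 alcohol F9.
- Acylation of F9 with 31 (Et3N, DMAP) would give 34.

**Further compounds**
F1 | step 15 | ethyl (2E,4S,5R,8E)-4-[2-(tert-butyldimethylsilyloxy)ethyl]-4,5,8,9-tetramethylundeca-2,8,10-trienoate | CC(C)(C)[Si](C)(C)OCC[C@@](/C=C/C(=O)OCC)(C)[C@H](C)CC/C(C)=C(\C)C=C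
F2 | step 15 | (2E,4S,5R,8E)-4-[2-(tert-butyldimethylsilyloxy)ethyl]-4,5,8,9-tetramethylundeca-2,8,10-trien-1-ol | CC(C)(C)[Si](C)(C)OCC[C@@](/C=C/CO)(C)[C@H](C)CC/C(C)=C(\C)C=C
F3 | step 15 | (2E,4S,5R,8E)-4-[2-(tert-butyldimethylsilyloxy)ethyl]-4,5,8,9-tetramethylundeca-2,8,10-trienal | CC(C)(C)[Si](C)(C)OCC[C@@](/C=C/C=O)(C)[C@H](C)CC/C(C)=C(\C)C=C
F4 | step 15 | (1R,4aR,7R,8S,8aR)-8-[2-(tert-butyldimethylsilyloxy)ethyl]-4,4a,7,8-tetramethyl-1,2,4a,5,6,7,8,8a-octahydronaphthalene-1-carbaldehyde | CC(C)(C)[Si](C)(C)OCC[C@@]1(C)[C@H](C)CC[C@@]2(C)C(C)=CC[C@@H](C=O)[C@H]12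
F5 | step 8 | (3S)-3-[(2R)-but-3-en-2-yl]-3-methyloxolan-2-one | O=C1OCC[C@@]1(C)[C@H](C)C=C
F6 | step 8 | (3S)-3-[(2R)-4-(9-borabicyclo[3.3.1]nonan-9-yl)butan-2-yl]-3-methyloxolan-2-one | O=C1OCC[C@@]1(C)[C@H](C)CCB2C3CCCC2CCC3
F7 | step 22 | (Z)-4-(tert-butyldimethylsilyloxy)-3-iodo-1-(triethylsilyloxy)but-2-ene | CC[Si](CC)(CC)OC/C=C(/CO[Si](C)(C)C(C)(C)C)I
F8 | step 22 | C15 triethylsilyl, C16 tert-butyldimethylsilyl bis-ether of the (E)-diol side chain on the (1S,2R,4aR,8aR)-decalin | CC[Si](CC)(CC)OC/C=C(/CO[Si](C)(C)C(C)(C)C)CC[C@@]1(C)[C@H](C)CC[C@@]2(C)C(C)=CCC[C@H]12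
F9 | step 22 | (E)-3-[(tert-butyldimethylsilyloxy)methyl]-5-[(1S,2R,4aR,8aR)-1,2,4a,5-tetramethyl-1,2,3,4,4a,7,8,8a-octahydronaphthalen-1-yl]pent-2-en-1-ol | OC/C=C(/CO[Si](C)(C)C(C)(C)C)CC[C@@]1(C)[C@H](C)CC[C@@]2(C)C(C)=CCC[C@H]12
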